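**Plan**

1. Retrosynthesis: the C8–O acyl bond and the C12 ester level (isopropenyl → acrylate) are cut last. Ring B is then cut at C5–C6 (aldol) while C5–C8 is re-formed, which traces the ring C5–C6–C7–C8–C9–C10 back to the cyclobutane C5–C8–C9–C10. Next come C7–C8 (allylindium + cyclobutanone) and the cyclobutane itself (enone + allene [2+2]).
2. Enabling feature: C6 is a carbinol flanked by C5 (α to the C4 ketone) and C7 (α to the C8 oxygen), so ring B is a double aldol. A C8 cyclobutanol that is β to the C4 ketone and carries C7–C6H=O opens by retro-aldol (C5–C8) and re-closes by aldol (C5–C6), inserting C7 and C6 into the four-membered ring.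
3. Forward order: ring A enone → cyclobutane (quaternary C10) → cyclobutanone → C6/C7/C11–C13 unit → two-atom enlargement to ring B → C8 reduction and esterification → isopropenyl to methyl acrylate → desilylation.
4. Stereochemistry: C1 from a CBS reduction; C10 relayed from C1 in the photocycloaddition; C5, C6, C7 from thermodynamic control in the ring enlargement (all equatorial on the trans-decalin); C8 from a dissolving-metal reduction (equatorial alcohol).

Key step: step 10

Remark 1: the target SMILES is read as 1β,6α-dihydroxy, 8α-acyloxy, 5α-H, 7α-H (side chain β), 10β-CH3; every substituent except the C10 methyl is equatorial on the trans-decalin.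
Remark 2: all intermediates carry the atom labels of the 15-noreudesmane skeleton of the target (ring carbons C1–C10, side chain C11–C13; C4 = ring-A carbonyl carbon; β = face of the C10 methyl).
Remark 3: compounds 1, 7, 11 and 19 are taken as commercial.

**Step 1**
Reactants: 1 4-methoxy-2-methylphenol
Product: 2 4,4-dimethoxy-2-methylcyclohexa-2,5-dien-1-one
Conditions: PhI(OAc)2, MeOH, 0 °C
Reagents that add atoms: methanol CO
Why: oxidative dearomatisation of a para-methoxyphenol with iodine(III) in methanol should give the quinone monoketal, which places the future C1 and C4 oxygens 1,4 on ring A.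

**Step 2**
Reactants: 2 4,4-dimethoxy-2-methylcyclohexa-2,5-dien-1-one
Product: 3 4,4-dimethoxy-2-methylcyclohex-2-en-1-one
Conditions: H2 (1 atm), RhCl(PPh3)3 (cat.), PhH/EtOH, rt
Reagents that add atoms: none
Why: homogeneous hydrogenation with Wilkinson's catalyst should saturate the disubstituted CH=CH bond and leave the trisubstituted methyl-bearing alkene, the ketone and the ketal untouched.

**Step 3**
Reactants: 3 4,4-dimethoxy-2-methylcyclohex-2-en-1-one
Product: 5 (R)-4-hydroxy-3-methylcyclohex-2-en-1-one, via allylic alcohol ketal 4 (not isolated)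
Conditions: (S)-Me-CBS (cat.), BH3·SMe2, THF, −20 °C; then 1 M HCl, THF, 0 °C
Reagents that add atoms: water O
Why: Corey–Bakshi–Shibata reduction with the α-methylalkenyl arm as the large group should give the (R)-carbinol (C1), and the acidic work-up hydrolyses the allylic ketal so that the carbonyl appears at C4 in conjugation with C5=C10.

**Step 4**
Reactants: 5 (R)-4-hydroxy-3-methylcyclohex-2-en-1-one
Product: 6 (R)-4-[(tert-butyldimethylsilyl)oxy]-3-methylcyclohex-2-en-1-one
Conditions: TBSCl, imidazole, DMF, rt
Reagents that add atoms: tert-butyldimethylsilyl chloride CC(C)(C)[Si](C)(C)Cl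
Why: standard silylation protects C1–OH through the oxidations to come and gives the bulky group that steers step 5.

**Step 5**
Reactants: 6 (R)-4-[(tert-butyldimethylsilyl)oxy]-3-methylcyclohex-2-en-1-one; 7 allene
Product: 8 cis-fused 5-(TBSO)-6-methyl-8-methylidenebicyclo[4.2.0]octan-2-one (C1β-OTBS, C10β-CH3, C5β-H; cyclobutane = C5, C8, C9, C10; exocyclic CH2 on C8)
Conditions: hν (350 nm, Pyrex), allene (excess), THF, −78 °C
Reagents that add atoms: none
Why: enone–allene [2+2] photocycloaddition should follow the usual head-to-head regiochemistry (central allene carbon to Cα, giving the β,γ-unsaturated ketone), add anti to the adjacent C1–OTBS so that the C10 methyl ends cis to the silyloxy group, and give the cis ring fusion.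

**Step 6**
Reactants: 8 photoadduct ketone
Product: 9 the corresponding C4 alcohol (4α-OH, cis to the four-membered ring)
Conditions: L-Selectride, THF, −78 °C; aq. NH4Cl
Reagents that add atoms: none
Why: hydride delivery to the convex face parks C4 at the alcohol level so that no aldol-labile 2-acylcyclobutanol exists before step 10; the C4 configuration is inconsequential because the carbon returns to a ketone.

**Step 7**
Reactants: 9 C4 alcohol with exocyclic methylene
Product: 10 cyclobutanone (C8=O) with free C4–OH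
Conditions: O3, CH2Cl2/MeOH, −78 °C; Me2S
Reagents that add atoms: ozone [O-][O+]=O
Why: ozonolysis of the 1,1-disubstituted alkene with reductive work-up gives the cyclobutanone; silyl ether and secondary alcohol are inert.

**Step 8**
Reactants: 11 ethyl (E)-4-bromo-3-methylbut-2-enoate
Product: 12 (E)-4-bromo-3-methylbut-2-en-1-ol
Conditions: DIBAL-H, CH2Cl2, −78 °C; Rochelle salt
Reagents that add atoms: none
Why: low-temperature DIBAL-H reduction of the conjugated ester gives the allylic alcohol and should leave the allylic bromide in place.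

**Step 9**
Reactants: 10 cyclobutanone; 12 (E)-4-bromo-3-methylbut-2-en-1-ol
Product: 13 triol: C8 tertiary cyclobutanol carrying CH(CH2OH)C(CH3)=CH2 at C8 (C7 = the CH, C6 = CH2OH), 4α-OH, 1β-OTBS; diastereomer mixture at C7 and C8
Conditions: In powder, THF/H2O (1:1), rt
Reagents that add atoms: none
Why: Barbier allylation, in which the allylindium reagent adds through its γ-carbon (SE2′) to the strained ketone and tolerates free hydroxyls, forms C7–C8 and leaves the isopropenyl group on C7; the C7/C8 configurations are erased or equilibrated in step 10.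

**Step 10**
Reactants: 13 triol
Product: 16 1β-(TBSO)-6α-hydroxy-7β-isopropenyl-15-nor-5αH-eudesmane-4,8-dione, via keto aldehyde cyclobutanol 14 (not isolated), via ring-opened diketo aldehyde 15 (not isolated)
Conditions: (COCl)2, DMSO, CH2Cl2, −78 °C; Et3N, −78 → 0 °C; then DBU (cat.), 0 °C
Reagents that add atoms: none
Why: Swern oxidation unveils the C4 ketone and the C6 aldehyde together, which turns the C8 carbinol into a 2-acylcyclobutanol; amine base then triggers retro-aldol cleavage of the strained C5–C8 bond to the C4 enol(ate) and the C8 ketone, and C5 adds to the C6 aldehyde, so the ring C5–C8–C9–C10 is enlarged by C7 and C6 to ring B. The closest known reaction type is the De Mayo retro-aldol opening of enone-photoadduct cyclobutanols, here followed in the same flask by an intramolecular aldol addition. Ring B closes by a 6-(enolexo)-exo-trig aldol. C5, C6 and C7 are set under thermodynamic control (reversible aldol, enolisable C5 and C7): trans-decalin with 6-OH and 7-isopropenyl equatorial, since an axial 6-OH would be syn-axial to the C10 methyl and the equatorial one can hydrogen-bond to the C4 carbonyl; C1 and C10 are carried over. The step needs cleavage of the ring bond C5–C8 and not of the exocyclic C7–C8 bond (secured by release of cyclobutane strain), attack of C5 on the aldehyde and not of C3 on the C8 ketone (the enol(ate) is born at C5 next to the more electrophilic carbonyl), and no migration of the isopropenyl double bond (low temperature, catalytic base, short time).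

**Step 11**
Reactants: 16 aldol
Product: 17 1β,6α-bis(TBSO)-7β-isopropenyl-15-nor-5αH-eudesmane-4,8-dione
Conditions: TBSOTf, 2,6-lutidine, CH2Cl2, −78 °C
Reagents that add atoms: tert-butyldimethylsilyl triflate CC(C)(C)[Si](C)(C)OS(=O)(=O)C(F)(F)F
Why: silylation of the hindered aldol hydroxyl with the silyl triflate under non-nucleophilic base locks the aldol against retro-aldol and dehydration and distinguishes O6 from the C8 oxygen to come.

**Step 12**
Reactants: 17 bis-silyl diketone
Product: 18 1β,6α-bis(TBSO)-7β-isopropenyl-15-nor-5αH-eudesmane-4α,8α-diol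
Conditions: Li, NH3(l)/THF, EtOH, −78 °C; NH4Cl
Reagents that add atoms: none
Why: dissolving-metal reduction gives the thermodynamically preferred equatorial alcohols, here the required 8α-OH (hydride reagents would attack anti to the syn-axial C10 methyl and give 8β), while the isolated alkene and silyl ethers are inert; C4 is reduced as well and is re-oxidised in step 17.

**Step 13**
Reactants: 19 methyl 2-(hydroxymethyl)acrylate
Product: 20 methyl 2-{[(tert-butyldimethylsilyl)oxy]methyl}acrylate
Conditions: TBSCl, imidazole, CH2Cl2, 0 °C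
Reagents that add atoms: tert-butyldimethylsilyl chloride CC(C)(C)[Si](C)(C)Cl
Why: routine protection of the primary allylic alcohol of the side-chain acid.

**Step 14**
Reactants: 20 silyl ether ester
Product: 21 2-{[(tert-butyldimethylsilyl)oxy]methyl}acrylic acid
Conditions: LiOH, THF/H2O, 0 °C; then 1 M HCl to pH 3
Reagents that add atoms: lithium hydroxide [Li+].[OH-]
Why: mild saponification of the methyl ester at 0 °C should leave the silyl ether and the acrylate double bond intact.

**Step 15**
Reactants: 18 4α,8α-diol; 21 2-{[(tert-butyldimethylsilyl)oxy]methyl}acrylic acid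
Product: 22 8α-{2-[(TBSO)methyl]acryloyloxy}-1β,6α-bis(TBSO)-7β-isopropenyl-15-nor-5αH-eudesman-4α-ol
Conditions: DCC, DMAP (cat.), CH2Cl2, 0 °C → rt
Reagents that add atoms: none
Why: Steglich esterification should acylate the open equatorial 8α-OH, whereas the C4 hydroxyl is shielded by the peri 6α-OTBS group (gauche to C4 across C5, anti to C8).

**Step 16**
Reactants: 22 8-ester with isopropenyl group
Product: 23 the corresponding 12-hydroxy compound (C7–C(=CH2)CH2OH; 4α-OH free)
Conditions: SeO2 (cat.), t-BuOOH, CH2Cl2, rt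
Reagents that add atoms: tert-butyl hydroperoxide CC(C)(C)OO
Why: selenium dioxide allylic oxidation of a 1,1-disubstituted alkene takes place at the methyl group in preference to the methine, and the electron-poor acrylate alkene does not react; any enal formed converges in step 17.

**Step 17**
Reactants: 23 4,12-diol
Product: 24 4-oxo-12-al (C7–C(=CH2)CHO)
Conditions: Dess–Martin periodinane, NaHCO3, CH2Cl2, 0 °C → rt
Reagents that add atoms: none
Why: buffered Dess–Martin oxidation converts the C4 carbinol back into the ketone and the allylic alcohol into the 2-substituted acrolein in one operation without epimerising C5.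

**Step 18**
Reactants: 24 keto enal
Product: 25 4-oxo-12-oic acid
Conditions: NaClO2, NaH2PO4, 2-methyl-2-butene, t-BuOH/H2O, 0 °C
Reagents that add atoms: sodium chlorite [Na+].[O-]Cl=O
Why: Pinnick oxidation is selective for the aldehyde and tolerates acrylates, ketone and silyl ethers.

**Step 19**
Reactants: 25 acrylic acid
Product: 26 methyl ester (tris-TBS ether of the target)
Conditions: TMSCHN2, PhMe/MeOH, 0 °C
Reagents that add atoms: (trimethylsilyl)diazomethane C[Si](C)(C)C=[N+]=[N-]
Why: neutral methylation of the carboxylic acid avoids base, which could cause β-elimination of the C8 acyloxy group; short contact limits dipolar addition to the acrylates.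

**Step 20**
Reactants: 26 tris-TBS ether
Product: 27 CNP0144895.1 (methyl 8α-{[2-(hydroxymethyl)acryloyl]oxy}-1β,6α-dihydroxy-4-oxo-15-nor-5αH-eudesm-11(13)-en-12-oate)
Conditions: HF·pyridine, THF/pyridine, 0 °C → rt
Reagents that add atoms: none
Why: buffered fluoride removes the three silyl ethers under mildly acidic conditions, which should avoid retro-aldol, acyl migration and lactonisation of the γ-hydroxy ester.

**Compound list**

1 | 4-methoxy-2-methylphenol | COc1ccc(O)c(C)c1 | starting material
2 | 4,4-dimethoxy-2-methylcyclohexa-2,5-dien-1-one | COC1(OC)C=CC(=O)C(C)=C1 | intermediate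
3 | 4,4-dimethoxy-2-methylcyclohex-2-en-1-one | COC1(OC)CCC(=O)C(C)=C1 | intermediate
4 | (R)-4,4-dimethoxy-2-methylcyclohex-2-en-1-ol (not isolated) | COC1(OC)C=C(C)[C@H](O)CC1 | intermediate
5 | (R)-4-hydroxy-3-methylcyclohex-2-en-1-one | O=C1C=C(C)[C@H](O)CC1 | intermediate
6 | (R)-4-[(tert-butyldimethylsilyl)oxy]-3-methylcyclohex-2-en-1-one | O=C1C=C(C)[C@H](O[Si](C)(C)C(C)(C)C)CC1 | intermediate
7 | allene (propa-1,2-diene) | C=C=C | starting material
8 | cis-fused 5-(TBSO)-6-methyl-8-methylidenebicyclo[4.2.0]octan-2-one; fusion H, CH3 and OTBS on one face | C=C1C[C@@]2(C)[C@H](O[Si](C)(C)C(C)(C)C)CCC(=O)[C@@H]12 | intermediate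
9 | C4 alcohol of 8 (OH cis to the four-membered ring) | C=C1C[C@@]2(C)[C@H](O[Si](C)(C)C(C)(C)C)CC[C@@H](O)[C@@H]12 | intermediate
10 | cyclobutanone: cis-fused 5-hydroxy-1-methyl-2-(TBSO)bicyclo[4.2.0]octan-7-one | O=C1C[C@@]2(C)[C@H](O[Si](C)(C)C(C)(C)C)CC[C@@H](O)[C@@H]12 | intermediate
11 | ethyl (E)-4-bromo-3-methylbut-2-enoate | CCOC(=O)/C=C(\C)CBr | starting material
12 | (E)-4-bromo-3-methylbut-2-en-1-ol | OC/C=C(\C)CBr | intermediate
13 | triol: 10 with C8(OH)–CH(CH2OH)C(CH3)=CH2 (C7/C8 diastereomer mixture, descriptors left open) | OCC(C(C)=C)C1(O)C[C@@]2(C)[C@H](O[Si](C)(C)C(C)(C)C)CC[C@@H](O)[C@@H]12 | intermediate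
14 | keto aldehyde cyclobutanol (not isolated; C7/C8 open) | O=CC(C(C)=C)C1(O)C[C@@]2(C)[C@H](O[Si](C)(C)C(C)(C)C)CCC(=O)[C@@H]12 | intermediate
15 | ring-opened diketo aldehyde (not isolated; C7 open) | O=CC(C(C)=C)C(=O)C[C@@]1(C)[C@H](O[Si](C)(C)C(C)(C)C)CCC(=O)C1 | intermediate
16 | 1β-(TBSO)-6α-hydroxy-7β-isopropenyl-15-nor-5αH-eudesmane-4,8-dione | O=C1C[C@@]2(C)[C@H](O[Si](C)(C)C(C)(C)C)CCC(=O)[C@@H]2[C@@H](O)[C@@H]1C(C)=C | intermediate
17 | 1β,6α-bis(TBSO)-7β-isopropenyl-15-nor-5αH-eudesmane-4,8-dione | O=C1C[C@@]2(C)[C@H](O[Si](C)(C)C(C)(C)C)CCC(=O)[C@@H]2[C@@H](O[Si](C)(C)C(C)(C)C)[C@@H]1C(C)=C | intermediate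
18 | 1β,6α-bis(TBSO)-7β-isopropenyl-15-nor-5αH-eudesmane-4α,8α-diol | O[C@H]1C[C@@]2(C)[C@H](O[Si](C)(C)C(C)(C)C)CC[C@@H](O)[C@@H]2[C@@H](O[Si](C)(C)C(C)(C)C)[C@@H]1C(C)=C | intermediate
19 | methyl 2-(hydroxymethyl)acrylate | C=C(CO)C(=O)OC | starting material
20 | methyl 2-{[(tert-butyldimethylsilyl)oxy]methyl}acrylate | C=C(CO[Si](C)(C)C(C)(C)C)C(=O)OC | intermediate
21 | 2-{[(tert-butyldimethylsilyl)oxy]methyl}acrylic acid | C=C(CO[Si](C)(C)C(C)(C)C)C(=O)O | intermediate
22 | 8α-ester of 18 with 21 (4α-OH free, 7β-isopropenyl) | C=C(CO[Si](C)(C)C(C)(C)C)C(=O)O[C@H]1C[C@@]2(C)[C@H](O[Si](C)(C)C(C)(C)C)CC[C@@H](O)[C@@H]2[C@@H](O[Si](C)(C)C(C)(C)C)[C@@H]1C(C)=C | intermediate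
23 | 12-hydroxy derivative of 22 (C7–C(=CH2)CH2OH) | C=C(CO[Si](C)(C)C(C)(C)C)C(=O)O[C@H]1C[C@@]2(C)[C@H](O[Si](C)(C)C(C)(C)C)CC[C@@H](O)[C@@H]2[C@@H](O[Si](C)(C)C(C)(C)C)[C@@H]1C(=C)CO | intermediate
24 | 4-oxo-12-al (C7–C(=CH2)CHO) | C=C(CO[Si](C)(C)C(C)(C)C)C(=O)O[C@H]1C[C@@]2(C)[C@H](O[Si](C)(C)C(C)(C)C)CCC(=O)[C@@H]2[C@@H](O[Si](C)(C)C(C)(C)C)[C@@H]1C(=C)C=O | intermediate
25 | 4-oxo-12-oic acid | C=C(CO[Si](C)(C)C(C)(C)C)C(=O)O[C@H]1C[C@@]2(C)[C@H](O[Si](C)(C)C(C)(C)C)CCC(=O)[C@@H]2[C@@H](O[Si](C)(C)C(C)(C)C)[C@@H]1C(=C)C(=O)O | intermediate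
26 | tris-TBS ether of the target (methyl ester) | C=C(CO[Si](C)(C)C(C)(C)C)C(=O)O[C@H]1C[C@@]2(C)[C@H](O[Si](C)(C)C(C)(C)C)CCC(=O)[C@@H]2[C@@H](O[Si](C)(C)C(C)(C)C)[C@@H]1C(=C)C(=O)OC | intermediate
27 | CNP0144895.1 | C=C(CO)C(=O)O[C@H]1C[C@@]2(C)[C@H](O)CCC(=O)[C@@H]2[C@@H](O)[C@@H]1C(=C)C(=O)OC | target

**Step count**

Total: 20 steps. Longest linear sequence: 17 steps (1–7, 9–12, 15–20); steps 8 and 13–14 are side branches.

**Steps most likely to fail**

Step 10 (ring enlargement). After ring opening, the 2-substituted β-keto aldehyde 15 may rest as its stabilised enol and not re-close. The aldol may also dehydrate, the isopropenyl double bond may move into conjugation with the C8 ketone, or C5/C7 may not fully equilibrate. The fallback closes ring B by a Michael addition and brings in the C6 oxygen afterwards. It sets out from 10 and comes back at 16. The cerium reagent made from (Z)-benzyl(2-iodo-3-methylbuta-1,3-dien-1-yl)dimethylsilane F1 (t-BuLi, then CeCl3; F1 from 2-methylbut-1-en-3-yne by silylcupration and iodination) adds to the cyclobutanone to give the 1-dienylcyclobutanol F2. Swern oxidation of the C4 carbinol and amine base open the four-membered ring by the same retro-aldol step, but C5 now adds irreversibly to the β-silyl enone (anionic two-carbon ring expansion of a 2-acyl-1-vinylcyclobutanol, with no acidic β-keto aldehyde on the path). α-Protonation gives the 6α-silyl dione F3. Tamao oxidation of the benzyldimethylsilyl group (TBAF; then H2O2, KHCO3) with retention gives 16.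

Step 16 (allylic oxidation). Oxidation may occur at the allylic methine C7, conversion may be low in the hindered late intermediate, or over-oxidation may occur. The fallback sets out from 22 and comes back at 24. Dess–Martin oxidation first restores the C4 ketone (isopropenyl ketone F4). Ene-type chlorination of the isopropenyl group with hypochlorous acid (Ca(OCl)2, CO2, CH2Cl2/H2O, 0 °C) gives the allylic chloride F5. Ganem oxidation (N-methylmorpholine N-oxide, MeCN) then gives enal 24.

Step 9 (Barbier allylation). The hindered ketone may couple at the unsubstituted allyl terminus (linear product) or react slowly. The fallback sets out from 10 and comes back at 13. The lithium dienolate generated with MeLi from (E)-1-(trimethylsilyloxy)-3-methylbuta-1,3-diene F6 (from 3-methylbut-2-enal, TMSCl, Et3N, NaI) adds through its α-carbon to the cyclobutanone at −78 °C to give the β-hydroxy aldehyde F7. NaBH4 then reduces the aldehyde to triol 13.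

**Further compounds**

F1 | step 10 | (Z)-benzyl(2-iodo-3-methylbuta-1,3-dien-1-yl)dimethylsilane | C=C(C)/C(I)=C/[Si](C)(C)Cc1ccccc1
F2 | step 10 | 1-dienylcyclobutanol: 10 with C8(OH)–C(isopropenyl)=CH–SiMe2Bn (C8 descriptor open) | C=C(C)/C(=C/[Si](C)(C)Cc3ccccc3)C1(O)C[C@@]2(C)[C@H](O[Si](C)(C)C(C)(C)C)CC[C@@H](O)[C@@H]12
F3 | step 10 | 6α-(benzyldimethylsilyl)-1β-(TBSO)-7β-isopropenyl-15-nor-5αH-eudesmane-4,8-dione | O=C1C[C@@]2(C)[C@H](O[Si](C)(C)C(C)(C)C)CCC(=O)[C@@H]2[C@@H]([Si](C)(C)Cc3ccccc3)[C@@H]1C(C)=C
F4 | step 16 | 4-oxo analogue of 22 (isopropenyl ketone) | C=C(CO[Si](C)(C)C(C)(C)C)C(=O)O[C@H]1C[C@@]2(C)[C@H](O[Si](C)(C)C(C)(C)C)CCC(=O)[C@@H]2[C@@H](O[Si](C)(C)C(C)(C)C)[C@@H]1C(C)=C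
F5 | step 16 | allylic chloride (C7–C(=CH2)CH2Cl, 4-oxo) | C=C(CO[Si](C)(C)C(C)(C)C)C(=O)O[C@H]1C[C@@]2(C)[C@H](O[Si](C)(C)C(C)(C)C)CCC(=O)[C@@H]2[C@@H](O[Si](C)(C)C(C)(C)C)[C@@H]1C(=C)CCl
F6 | step 9 | (E)-1-(trimethylsilyloxy)-3-methylbuta-1,3-diene | C=C(C)/C=C/O[Si](C)(C)C
F7 | step 9 | β-hydroxy aldehyde: 10 with C8(OH)–CH(CHO)C(CH3)=CH2 (C7/C8 descriptors open) | O=CC(C(C)=C)C1(O)C[C@@]2(C)[C@H](O[Si](C)(C)C(C)(C)C)CC[C@@H](O)[C@@H]12
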